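A direct plan would take both rings as finished arenes: the ring B phenol A1 (methyl 4-hydroxy-2-methoxy-3,5,6-trimethylbenzoate) and, for ring A, the symmetric dialdehyde A2 (4,6-dihydroxy-2,5-dimethylbenzene-1,3-dicarbaldehyde), which twofold Duff formylation of 2,5-dimethylresorcinol A3 would supply.
It would join A1 and A2 in the last step by carbene-catalysed oxidative esterification of one of the two formyl groups of A2.
Weak point 1, the oxidative joining of the two rings: it would have to acylate a phenol flanked by two methyl groups with an acyl donor flanked by methyl and hydroxyl, stop after one of two identical formyl groups, and tolerate the free phenols of A2. None of these three demands has close precedent, and the whole risk would fall on the last step.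
Weak point 2, the twofold formylation of A3: the second formyl group would have to enter a ring already deactivated by the first, and the product is a symmetric compound whose symmetry must then be broken again with A2 in excess.

**Retrosynthetic overview**
- The ester C–O bond would be made early, between the ring B phenol and unbranched but-2-ynoic acid, whose acyl carbon has no ortho substituents.
- Key disconnection: bonds C1–C2 and C5–C6 of ring A, by Diels–Alder reaction and aromatization. The aryl but-2-ynoate supplies the ester carbon, C1, C6 and the 6-methyl; a 1-methoxy-2-methyl-1,3-bis(silyloxy)diene supplies C2–C5 with both oxygens and the 3-methyl.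
- Ring order: ring B comes from atraric acid, ring A is closed on the finished ester, and C5 of ring A, the only unsubstituted aromatic position of the depside, is formylated last.
- The design needs no ring-to-ring esterification, no dialdehyde and no desymmetrisation.

Key step: step 6

Remark: the target has no stereocentre; the stereogenic carbons of the transient intermediates are racemic and are destroyed.

Step 1
Reactants: 1 methyl 2,4-dihydroxy-3,6-dimethylbenzoate (atraric acid)
Product: 3 methyl 4-(benzyloxy)-2-methoxy-3,6-dimethylbenzoate, via mono-benzyl ether 2 (not isolated)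
Conditions: BnBr (1.05 equiv), K2CO3 (3 equiv), DMF, rt; then MeI (3 equiv), 50 °C (sealed)
Reagents that add atoms: benzyl bromide BrCc1ccccc1; iodomethane CI
Why: Williamson ether synthesis in two stages in one pot, in which the free 4-hydroxyl should be benzylated at rt and the 2-hydroxyl, hydrogen-bonded to the ester carbonyl, should react only in the later forced methylation; no stereocentre is formed.

Step 2
Reactants: 3 methyl 4-(benzyloxy)-2-methoxy-3,6-dimethylbenzoate
Product: 5 methyl 4-(benzyloxy)-5-formyl-2-methoxy-3,6-dimethylbenzoate, via chloro ether 4 (not isolated)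
Conditions: Cl2CHOMe (2 equiv), SnCl4 (2.5 equiv), CH2Cl2, −20 → 0 °C; then ice-cold 1 M HCl
Reagents that add atoms: dichloromethyl methyl ether COC(Cl)Cl; water O
Why: Rieche formylation at C5, the only free ring position, which is ortho to the benzyloxy and para to the methoxy group, followed by hydrolysis of the racemic chloro ether on work-up; any loss of the benzyl group here would be harmless because step 3 removes it.

Step 3
Reactants: 5 methyl 4-(benzyloxy)-5-formyl-2-methoxy-3,6-dimethylbenzoate
Product: 8 methyl 4-hydroxy-2-methoxy-3,5,6-trimethylbenzoate, via free-phenol aldehyde 6 (not isolated), via benzylic alcohol 7 (not isolated)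
Conditions: H2 (4 bar), 10% Pd/C, AcOH, HCl (cat.), 40 °C
Reagents that add atoms: none
Why: Catalytic hydrogenolysis, in which the benzyl ether is cleaved, the ortho-hydroxy benzaldehyde is hydrogenated to the benzylic alcohol and this, ionised under acid, is reduced to the methyl group, while the ester and the methyl ether should stay untouched; no stereocentre is formed.

Step 4
Reactants: 8 methyl 4-hydroxy-2-methoxy-3,5,6-trimethylbenzoate; 9 but-2-ynoic acid
Product: 10 3-methoxy-4-(methoxycarbonyl)-2,5,6-trimethylphenyl but-2-ynoate
Conditions: DCC (1.3 equiv), DMAP (0.1 equiv), CH2Cl2, 0 °C → rt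
Reagents that add atoms: none
Why: Steglich esterification, which should succeed with this di-ortho-methyl phenol because the acyl carbon of 9 carries only a linear alkynyl group and 8 has no other nucleophilic site; no stereocentre is formed.

Step 5
Reactants: 11 methyl 2-methyl-3-oxobutanoate
Product: 13 1-methoxy-2-methyl-1,3-bis(trimethylsilyloxy)buta-1,3-diene, via mono silyl enol ether 12 (not isolated)
Conditions: TMSCl (1.5 equiv), Et3N (1.6 equiv), pentane, rt; filter under argon, concentrate; then LiN(iPr)2 (1.2 equiv), THF, −78 °C; TMSCl (1.3 equiv), −78 °C → rt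
Reagents that add atoms: chlorotrimethylsilane C[Si](C)(C)Cl
Why: Stepwise enol silylation, the standard way to 1-alkoxy-1,3-bis(silyloxy)dienes: the enol oxygen of the β-keto ester is silylated first, the lithium amide then removes a γ-hydrogen from the vinylogous methyl group of 12 and the extended ester enolate is silylated on oxygen; the geometry of the ketene acetal double bond does not matter because that carbon becomes aromatic.

Step 6
Reactants: 10 3-methoxy-4-(methoxycarbonyl)-2,5,6-trimethylphenyl but-2-ynoate; 13 1-methoxy-2-methyl-1,3-bis(trimethylsilyloxy)buta-1,3-diene (3 equiv)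
Product: 15 3-methoxy-4-(methoxycarbonyl)-2,5,6-trimethylphenyl 2,4-dihydroxy-3,6-dimethylbenzoate, via cyclohexa-1,4-diene adduct 14 (not isolated)
Conditions: toluene, 120 °C, sealed tube; then 1 M HCl, THF, rt
Reagents that add atoms: none
Why: Diels–Alder reaction with normal electron demand followed by aromatization: the unsubstituted C4 terminus of diene 13, towards which all three oxygen donors push electron density, bonds to the methyl-bearing β-carbon of ynoate 10 and the ketene acetal carbon bonds to the α-carbon, so the hydroxyl from the ketene acetal ends up ortho to the ester (C2), the diene methyl between the two oxygens (C3) and the alkyne methyl at C6. The closest known reaction type is the cycloaddition of 1,1-dialkoxy- and 1-alkoxy-1-silyloxy-3-silyloxybuta-1,3-dienes with β-alkyl propiolates, which gives 6-alkyl-2,4-dioxygenated benzoates after loss of alcohol. Ring A is closed by an intermolecular [4+2] cycloaddition that forms C1–C2 and C5–C6 in one operation; the cyclohexa-1,4-diene 14 should then lose methanol from its mixed methyl silyl ketal carbon together with one hydrogen of the ring CH2 group under the acidic work-up, which also hydrolyses both silyl ethers. No stereocentre remains, because the racemic ketal carbon of 14 becomes aromatic. The step needs regioselectivity, which the matched polarisation of the two partners secures, and chemoselectivity, which the substrate secures: 10 has no acidic hydrogen that could quench the diene, its aryl ester lowers the alkyne LUMO, and its only other electrophile, the methyl ester of ring B, is flanked by methoxy and methyl groups; the excess of 13 covers losses by protodesilylation.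

Step 7
Reactants: 15 3-methoxy-4-(methoxycarbonyl)-2,5,6-trimethylphenyl 2,4-dihydroxy-3,6-dimethylbenzoate
Product: 17 3-methoxy-4-(methoxycarbonyl)-2,5,6-trimethylphenyl 3-formyl-4,6-dihydroxy-2,5-dimethylbenzoate (target), via chloro ether 16 (not isolated)
Conditions: Cl2CHOMe (2 equiv), TiCl4 (4 equiv), CH2Cl2, −20 → 0 °C; then ice-cold 1 M HCl
Reagents that add atoms: dichloromethyl methyl ether COC(Cl)Cl; water O
Why: Rieche formylation directed by the titanium phenolate to C5 of ring A, which is ortho to the 4-hydroxyl, para to the 2-hydroxyl and the only aromatic C–H of the molecule, so neither a regioisomer nor a second formylation is possible; the racemic chloro ether is hydrolysed on work-up and no stereocentre is formed.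

**Compound list**
1 | methyl 2,4-dihydroxy-3,6-dimethylbenzoate (atraric acid) | COC(=O)c1c(C)cc(O)c(C)c1O | starting material
2 | methyl 4-(benzyloxy)-2-hydroxy-3,6-dimethylbenzoate | COC(=O)c1c(C)cc(OCc2ccccc2)c(C)c1O | intermediate
3 | methyl 4-(benzyloxy)-2-methoxy-3,6-dimethylbenzoate | COC(=O)c1c(C)cc(OCc2ccccc2)c(C)c1OC | intermediate
4 | methyl 4-(benzyloxy)-5-[chloro(methoxy)methyl]-2-methoxy-3,6-dimethylbenzoate (racemic, transient) | COC(=O)c1c(C)c(C(Cl)OC)c(OCc2ccccc2)c(C)c1OC | intermediate
5 | methyl 4-(benzyloxy)-5-formyl-2-methoxy-3,6-dimethylbenzoate | COC(=O)c1c(C)c(C=O)c(OCc2ccccc2)c(C)c1OC | intermediate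
6 | methyl 5-formyl-4-hydroxy-2-methoxy-3,6-dimethylbenzoate | COC(=O)c1c(C)c(C=O)c(O)c(C)c1OC | intermediate
7 | methyl 4-hydroxy-5-(hydroxymethyl)-2-methoxy-3,6-dimethylbenzoate | COC(=O)c1c(C)c(CO)c(O)c(C)c1OC | intermediate
8 | methyl 4-hydroxy-2-methoxy-3,5,6-trimethylbenzoate | COC(=O)c1c(C)c(C)c(O)c(C)c1OC | intermediate
9 | but-2-ynoic acid | CC#CC(=O)O | starting material
10 | 3-methoxy-4-(methoxycarbonyl)-2,5,6-trimethylphenyl but-2-ynoate | COC(=O)c1c(C)c(C)c(OC(=O)C#CC)c(C)c1OC | intermediate
11 | methyl 2-methyl-3-oxobutanoate | COC(=O)C(C)C(C)=O | starting material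
12 | methyl 2-methyl-3-(trimethylsilyloxy)but-2-enoate (mixture of double-bond isomers) | COC(=O)C(C)=C(C)O[Si](C)(C)C | intermediate
13 | 1-methoxy-2-methyl-1,3-bis(trimethylsilyloxy)buta-1,3-diene (mixture of ketene acetal double-bond isomers) | COC(O[Si](C)(C)C)=C(C)C(=C)O[Si](C)(C)C | intermediate
14 | 3-methoxy-4-(methoxycarbonyl)-2,5,6-trimethylphenyl 6-methoxy-2,5-dimethyl-4,6-bis(trimethylsilyloxy)cyclohexa-1,4-diene-1-carboxylate (racemic, transient) | COC(=O)c1c(C)c(C)c(OC(=O)C2=C(C)CC(O[Si](C)(C)C)=C(C)C2(OC)O[Si](C)(C)C)c(C)c1OC | intermediate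
15 | 3-methoxy-4-(methoxycarbonyl)-2,5,6-trimethylphenyl 2,4-dihydroxy-3,6-dimethylbenzoate | COC(=O)c1c(C)c(C)c(OC(=O)c2c(C)cc(O)c(C)c2O)c(C)c1OC | intermediate
16 | 3-methoxy-4-(methoxycarbonyl)-2,5,6-trimethylphenyl 3-[chloro(methoxy)methyl]-4,6-dihydroxy-2,5-dimethylbenzoate (racemic, transient) | COC(=O)c1c(C)c(C)c(OC(=O)c2c(C)c(C(Cl)OC)c(O)c(C)c2O)c(C)c1OC | intermediate
17 | 3-methoxy-4-(methoxycarbonyl)-2,5,6-trimethylphenyl 3-formyl-4,6-dihydroxy-2,5-dimethylbenzoate | COC(=O)c1c(C)c(C)c(OC(=O)c2c(C)c(C=O)c(O)c(C)c2O)c(C)c1OC | target

Total step count: 7. Longest linear sequence: 6 steps (steps 1, 2, 3, 4, 6 and 7); step 5 is a one-step side branch.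

**Steps most likely to fail**

Step 6. The cycloaddition to the β-methyl alkyne may be slower than thermal silyl migration and protodesilylation of the diene, or may stop after conjugate addition without ring closure. The fallback gives up the benzannulation for a classical depside coupling with a protected ring A acid. It sets out from 8 (with 1 as second starting point) and comes back at 15. Atraric acid 1 would be dibenzylated (BnBr, K2CO3, DMF, 60 °C) to methyl 2,4-bis(benzyloxy)-3,6-dimethylbenzoate F1 and saponified (KOH, DMSO/H2O, 90 °C) to 2,4-bis(benzyloxy)-3,6-dimethylbenzoic acid F2. This acid would be coupled with 8 through its mixed anhydride ((CF3CO)2O, toluene, rt) to 3-methoxy-4-(methoxycarbonyl)-2,5,6-trimethylphenyl 2,4-bis(benzyloxy)-3,6-dimethylbenzoate F3. Hydrogenolysis (H2, 10% Pd/C, EtOAc, rt) should then give 15.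

Step 7. Lewis acid-assisted cleavage of the aryl ester, or demethylation of the methoxy group next to the ring B ester, may compete with a formylation that is slowed by titanium chelation of the salicylate. The fallback brings in the carbon at the alcohol level without a strong Lewis acid and oxidises it afterwards. It sets out from 15 and comes back at 17. Boronate-templated ortho-hydroxymethylation (PhB(OH)2, paraformaldehyde, EtCO2H (cat.), toluene, reflux with removal of water) should give 3-methoxy-4-(methoxycarbonyl)-2,5,6-trimethylphenyl 7-hydroxy-5,8-dimethyl-2-phenyl-4H-1,3,2-benzodioxaborine-6-carboxylate F4. Transesterification with propane-1,3-diol (THF, rt) should free 3-methoxy-4-(methoxycarbonyl)-2,5,6-trimethylphenyl 4,6-dihydroxy-3-(hydroxymethyl)-2,5-dimethylbenzoate F5, and MnO2 (CH2Cl2, rt) should oxidise the benzylic alcohol to 17.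

Step 3. The hydrogenation may stall at the benzylic alcohol, or begin to saturate the ring under the forcing acidic conditions. The fallback installs the methyl group by cross-coupling instead of formylation and reduction. It sets out from 3 and comes back at 8, so it replaces steps 2 and 3. Bromination (NBS, MeCN, 0 °C → rt) at the only free position should give methyl 4-(benzyloxy)-5-bromo-2-methoxy-3,6-dimethylbenzoate F6. Suzuki–Miyaura methylation (trimethylboroxine, Pd(PPh3)4, K2CO3, dioxane/H2O, 100 °C) should give methyl 4-(benzyloxy)-2-methoxy-3,5,6-trimethylbenzoate F7, and mild hydrogenolysis (H2, 1 bar, 10% Pd/C, EtOAc, rt) should give 8.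

Further compounds
F1 | step 6 | methyl 2,4-bis(benzyloxy)-3,6-dimethylbenzoate | COC(=O)c1c(C)cc(OCc2ccccc2)c(C)c1OCc1ccccc1
F2 | step 6 | 2,4-bis(benzyloxy)-3,6-dimethylbenzoic acid | OC(=O)c1c(C)cc(OCc2ccccc2)c(C)c1OCc1ccccc1
F3 | step 6 | 3-methoxy-4-(methoxycarbonyl)-2,5,6-trimethylphenyl 2,4-bis(benzyloxy)-3,6-dimethylbenzoate | COC(=O)c1c(C)c(C)c(OC(=O)c2c(C)cc(OCc3ccccc3)c(C)c2OCc2ccccc2)c(C)c1OC
F4 | step 7 | 3-methoxy-4-(methoxycarbonyl)-2,5,6-trimethylphenyl 7-hydroxy-5,8-dimethyl-2-phenyl-4H-1,3,2-benzodioxaborine-6-carboxylate | COC(=O)c1c(C)c(C)c(OC(=O)c2c(C)c3COB(c4ccccc4)Oc3c(C)c2O)c(C)c1OC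
F5 | step 7 | 3-methoxy-4-(methoxycarbonyl)-2,5,6-trimethylphenyl 4,6-dihydroxy-3-(hydroxymethyl)-2,5-dimethylbenzoate | COC(=O)c1c(C)c(C)c(OC(=O)c2c(C)c(CO)c(O)c(C)c2O)c(C)c1OC
F6 | step 3 | methyl 4-(benzyloxy)-5-bromo-2-methoxy-3,6-dimethylbenzoate | COC(=O)c1c(C)c(Br)c(OCc2ccccc2)c(C)c1OC
F7 | step 3 | methyl 4-(benzyloxy)-2-methoxy-3,5,6-trimethylbenzoate | COC(=O)c1c(C)c(C)c(OCc2ccccc2)c(C)c1OC
A1 | direct plan | methyl 4-hydroxy-2-methoxy-3,5,6-trimethylbenzoate | COC(=O)c1c(C)c(C)c(O)c(C)c1OC
A2 | direct plan | 4,6-dihydroxy-2,5-dimethylbenzene-1,3-dicarbaldehyde | O=Cc1c(C)c(C=O)c(O)c(C)c1O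
A3 | direct plan | 2,5-dimethylbenzene-1,3-diol (2,5-dimethylresorcinol) | Cc1cc(O)c(C)c(O)c1
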